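**Retrosynthetic overview**
1. The strategy rests on the C3''=C4'' double bond of the 2,2-dimethyl-2H-pyran ring (ring D), which is fused to ring B at C4'–C5'. C4'' is a styrenic CH on C5', and C3'' sits on the gem-dimethyl carbon C2'' carried by O-4'. Retro-metathesis therefore cuts this alkene into a 5'-vinyl group and a 4'-O-(1,1-dimethylallyl) ether.
2. The vinyl group comes from a 5'-bromide (Stille). The tert-allyl ether comes from the free 4'-phenol and the tert-butyl carbonate of 2-methylbut-3-en-2-ol (Pd). O-7 and O-2' stay silylated to the end.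
3. Ring C: the O1–C2 bond is made by Mitsunobu closure. The C3–C4 bond and the (3R) centre come from Evans benzylation of a ring-B arylacetyl imide with a ring-A benzyl bromide.
4. The ring-B acid comes from 5-bromo-2,4-dihydroxybenzaldehyde by C3-prenylation, 4-O-allyl/2-O-TBS protection and one-carbon homologation. The ring-A bromide comes from 2,4-dihydroxybenzaldehyde.
5. Ring order: A and B are bought, C is closed in step 15, D in step 19, then the silyl groups are removed.

Key step: step 19

Remark: isoflavan numbering is used (chroman O1–C8a, ring B primed, pyran ring double-primed). TBS = tert-butyldimethylsilyl and prenyl = 3-methylbut-2-en-1-yl. Enol ether 6 is carried on as its E/Z mixture because both isomers give the same aldehyde.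

**Step 1**
Reactants: 1 5-bromo-2,4-dihydroxybenzaldehyde; 2 prenyl bromide
Product: 3 5-bromo-2,4-dihydroxy-3-prenylbenzaldehyde
Conditions: KOH (aq, 10 %), 0 °C → rt; mild acidification (pH 5)
Reagents that add atoms: none
Why: Nuclear C-prenylation of a resorcinol-type phenolate in water, where solvation of the oxygens steers the allylic bromide to carbon, and C3 between the two oxygens is the only activated free position because C5 carries bromine.

**Step 2**
Reactants: 3 5-bromo-2,4-dihydroxy-3-prenylbenzaldehyde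
Product: 4 4-(allyloxy)-5-bromo-2-hydroxy-3-prenylbenzaldehyde
Conditions: allyl bromide (1.05 equiv), K2CO3 (1.05 equiv), DMF, rt
Reagents that add atoms: allyl bromide, C=CCBr
Why: Williamson etherification that should pick the more acidic 4-OH (para to CHO, ortho to Br), since the 2-OH is held in a hydrogen bond to the aldehyde.

**Step 3**
Reactants: 4 4-(allyloxy)-5-bromo-2-hydroxy-3-prenylbenzaldehyde
Product: 5 4-(allyloxy)-5-bromo-2-(TBSO)-3-prenylbenzaldehyde
Conditions: TBSOTf, 2,6-lutidine, CH2Cl2, 0 °C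
Reagents that add atoms: tert-butyldimethylsilyl triflate, CC(C)(C)[Si](C)(C)OS(=O)(=O)C(F)(F)F
Why: O-silylation with the triflate overcomes the hydrogen bond and the two ortho substituents, and those same neighbours later shield this silyl ether.

**Step 4**
Reactants: 5 4-(allyloxy)-5-bromo-2-(TBSO)-3-prenylbenzaldehyde
Product: 6 4-(allyloxy)-5-bromo-1-(2-methoxyvinyl)-2-(TBSO)-3-prenylbenzene (E/Z mixture)
Conditions: MeOCH2PPh3Cl, NaHMDS, THF, 0 °C; then 5, 0 °C → rt
Reagents that add atoms: (methoxymethyl)triphenylphosphonium chloride, COC[P+](c1ccccc1)(c1ccccc1)c1ccccc1.[Cl-]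
Why: Wittig olefination with the preformed methoxymethylene ylide adds the future C2 carbon through an oxaphosphetane, so no free alkoxide arises next to the ortho silyl ether.

**Step 5**
Reactants: 6 4-(allyloxy)-5-bromo-1-(2-methoxyvinyl)-2-(TBSO)-3-prenylbenzene
Product: 7 [4-(allyloxy)-5-bromo-2-(TBSO)-3-prenylphenyl]acetaldehyde
Conditions: 2 M HCl (aq), THF, 40 °C, stopped at full conversion; crude product used at once
Reagents that add atoms: water, O
Why: Acid-catalysed enol ether hydrolysis (C-protonation, capture of the oxocarbenium ion by water, loss of methanol); the doubly ortho-flanked aryl silyl ether, the allyl ether and the prenyl group, which has no free neighbouring phenol, should tolerate dilute acid.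

**Step 6**
Reactants: 7 [4-(allyloxy)-5-bromo-2-(TBSO)-3-prenylphenyl]acetaldehyde
Product: 8 [4-(allyloxy)-5-bromo-2-(TBSO)-3-prenylphenyl]acetic acid
Conditions: NaClO2, NaH2PO4, 2-methylbut-2-ene (large excess), t-BuOH/H2O, 0 °C → rt
Reagents that add atoms: sodium chlorite, [Na+].[O-]Cl=O
Why: Pinnick oxidation takes the aldehyde to the acid without enolisation problems, and the excess of scavenger alkene traps HOCl before it reaches the prenyl and allyl groups.

**Step 7**
Reactants: 8 [4-(allyloxy)-5-bromo-2-(TBSO)-3-prenylphenyl]acetic acid; 9 (R)-4-benzyloxazolidin-2-one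
Product: 11 (R)-4-benzyl-3-{[4-(allyloxy)-5-bromo-2-(TBSO)-3-prenylphenyl]acetyl}oxazolidin-2-one, via pivaloyl mixed anhydride 10 (not isolated)
Conditions: PivCl, Et3N, THF, −20 °C; then LiCl, 9, −20 °C → rt
Reagents that add atoms: pivaloyl chloride, CC(C)(C)C(=O)Cl (its acyl group is held only in 10)
Why: Mixed-anhydride N-acylation of the oxazolidinone under LiCl/Et3N conditions attacks the less hindered arylacetyl carbonyl and needs no alkyllithium next to the aryl bromide.

**Step 8**
Reactants: 12 2,4-dihydroxybenzaldehyde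
Product: 13 4-(TBSO)-2-hydroxybenzaldehyde
Conditions: TBSCl (1.05 equiv), imidazole, CH2Cl2, 0 °C
Reagents that add atoms: tert-butyldimethylsilyl chloride, CC(C)(C)[Si](C)(C)Cl
Why: Selective silylation of the free 4-OH, while the chelated 2-OH reacts much more slowly.

**Step 9**
Reactants: 13 4-(TBSO)-2-hydroxybenzaldehyde
Product: 14 2-(allyloxy)-4-(TBSO)benzaldehyde
Conditions: allyl alcohol, PPh3, DIAD, THF, 0 °C → rt
Reagents that add atoms: allyl alcohol, C=CCO
Why: Mitsunobu etherification of the acidic salicylaldehyde phenol runs under neutral conditions, so the base-labile para-formyl aryl silyl ether is neither cleaved nor scrambled.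

**Step 10**
Reactants: 14 2-(allyloxy)-4-(TBSO)benzaldehyde
Product: 15 [2-(allyloxy)-4-(TBSO)phenyl]methanol
Conditions: NaBH4, THF/EtOH, 0 °C
Reagents that add atoms: none
Why: Borohydride reduction of an aromatic aldehyde is fast at 0 °C and leaves the silyl and allyl ethers alone.

**Step 11**
Reactants: 15 [2-(allyloxy)-4-(TBSO)phenyl]methanol
Product: 16 2-(allyloxy)-4-(TBSO)benzyl bromide
Conditions: CBr4, PPh3, CH2Cl2, 0 °C; short silica plug, used at once
Reagents that add atoms: carbon tetrabromide, BrC(Br)(Br)Br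
Why: The Appel reaction makes the electron-rich and therefore labile benzylic bromide under neutral conditions.

**Step 12**
Reactants: 11 (R)-4-benzyl-3-{[4-(allyloxy)-5-bromo-2-(TBSO)-3-prenylphenyl]acetyl}oxazolidin-2-one; 16 2-(allyloxy)-4-(TBSO)benzyl bromide
Product: 18 (R)-4-benzyl-3-{(2R)-3-[2-(allyloxy)-4-(TBSO)phenyl]-2-[4-(allyloxy)-5-bromo-2-(TBSO)-3-prenylphenyl]propanoyl}oxazolidin-2-one, via sodium Z-enolate 17 (not isolated)
Conditions: NaHMDS (1.05 equiv), THF, −78 °C; then 16 (1.5 equiv), −78 → −30 °C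
Reagents that add atoms: sodium hexamethyldisilazide, C[Si](C)(C)[N-][Si](C)(C)C.[Na+] (sodium is held only in 17)
Why: In this Evans asymmetric alkylation the sodium-chelated Z-enolate is shielded on one face by the C4 benzyl group of the (R)-auxiliary, so the reactive benzylic bromide enters from the open face, sets the future C3 as (R) and forms the C3–C4 bond.

**Step 13**
Reactants: 18 (R)-4-benzyl-3-{(2R)-3-[2-(allyloxy)-4-(TBSO)phenyl]-2-[4-(allyloxy)-5-bromo-2-(TBSO)-3-prenylphenyl]propanoyl}oxazolidin-2-one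
Product: 19 (2R)-3-[2-(allyloxy)-4-(TBSO)phenyl]-2-[4-(allyloxy)-5-bromo-2-(TBSO)-3-prenylphenyl]propan-1-ol
Conditions: LiBH4, H2O (1 equiv), Et2O, 0 °C
Reagents that add atoms: none
Why: Reductive removal of the auxiliary with LiBH4/H2O attacks the exocyclic imide carbonyl without enolising the α-aryl centre, so the configuration is kept and 9 is recovered.

**Step 14**
Reactants: 19 (2R)-3-[2-(allyloxy)-4-(TBSO)phenyl]-2-[4-(allyloxy)-5-bromo-2-(TBSO)-3-prenylphenyl]propan-1-ol
Product: 20 (2R)-2-[5-bromo-4-hydroxy-2-(TBSO)-3-prenylphenyl]-3-[2-hydroxy-4-(TBSO)phenyl]propan-1-ol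
Conditions: Pd(PPh3)4 (5 mol %), morpholine, THF, rt
Reagents that add atoms: none
Why: Tsuji–Trost deallylation ionises both aryl allyl ethers and passes the allyl groups to morpholine, while the electron-rich hindered aryl bromide does not undergo oxidative addition at room temperature.

**Step 15**
Reactants: 20 (2R)-2-[5-bromo-4-hydroxy-2-(TBSO)-3-prenylphenyl]-3-[2-hydroxy-4-(TBSO)phenyl]propan-1-ol
Product: 21 (3R)-5'-bromo-4'-hydroxy-3'-prenyl-7,2'-bis(TBSO)isoflavan
Conditions: PPh3, DIAD, THF (0.01 M), 0 °C → rt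
Reagents that add atoms: none
Why: Intramolecular Mitsunobu etherification (6-exo-tet) closes ring C at the primary carbon without touching C3; the 4'-OH lies para to the side chain and cannot reach it, O-2' is silylated, and dilution suppresses intermolecular etherification.

**Step 16**
Reactants: 21 (3R)-5'-bromo-4'-hydroxy-3'-prenyl-7,2'-bis(TBSO)isoflavan
Product: 22 (3R)-4'-hydroxy-3'-prenyl-5'-vinyl-7,2'-bis(TBSO)isoflavan
Conditions: Bu3SnCH=CH2, Pd(PPh3)4 (5 mol %), BHT (trace), toluene, 105 °C; work-up without fluoride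
Reagents that add atoms: tributyl(vinyl)stannane, C=C[Sn](CCCC)(CCCC)CCCC
Why: Stille vinylation of an aryl bromide is base-free and fluoride-free, so the aryl silyl ethers and the free phenol are tolerated, and running it before the ether formation keeps the Pd-labile tert-allyl ether away from hot Pd(0).

**Step 17**
Reactants: 23 2-methylbut-3-en-2-ol
Product: 25 tert-butyl 2-methylbut-3-en-2-yl carbonate, via lithium alkoxide 24 (not isolated)
Conditions: n-BuLi, THF, −78 → 0 °C; then Boc2O, 0 °C → rt
Reagents that add atoms: di-tert-butyl dicarbonate, CC(C)(C)OC(=O)OC(=O)OC(C)(C)C; n-butyllithium, [Li]CCCC (lithium is held only in 24)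
Why: O-acylation of the preformed tertiary alkoxide with Boc2O activates the alcohol, which cannot itself alkylate a phenol, as a leaving group for palladium.

**Step 18**
Reactants: 22 (3R)-4'-hydroxy-3'-prenyl-5'-vinyl-7,2'-bis(TBSO)isoflavan; 25 tert-butyl 2-methylbut-3-en-2-yl carbonate
Product: 26 (3R)-4'-(2-methylbut-3-en-2-yloxy)-3'-prenyl-5'-vinyl-7,2'-bis(TBSO)isoflavan
Conditions: Pd(PPh3)4 (5–10 mol %), THF, 0–5 °C
Reagents that add atoms: none
Why: Decarboxylative Tsuji–Trost O-allylation, in which the tert-butoxide released from the carbonate deprotonates the only free phenol and the phenoxide attacks the more substituted, more cationic terminus of the 1,1-dimethyl-π-allyl palladium complex under kinetic control, the low temperature preventing re-ionisation to the linear ether.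

**Step 19**
Reactants: 26 (3R)-4'-(2-methylbut-3-en-2-yloxy)-3'-prenyl-5'-vinyl-7,2'-bis(TBSO)isoflavan
Product: 27 bis-TBS ether of the (3R) target (7,2'-bis(TBSO)-3'-prenyl-2'',2''-dimethylpyrano[4',5'] isoflavan)
Conditions: Grubbs II (5 mol %), 1,4-benzoquinone (10 mol %), CH2Cl2 (0.005 M), 40 °C, argon sparge
Reagents that add atoms: none
Why: Ring-closing olefin metathesis by the Chauvin mechanism: the ruthenium carbene first exchanges with the open 5'-vinyl group, the resulting aryl alkylidene adds [2+2] to the monosubstituted alkene of the adjacent O-CMe2CH=CH2 arm, and cycloreversion of the ruthenacyclobutane gives C3''=C4'' and Ru=CH2, which sheds ethylene on loading the next styrene. The closest known reaction type is the RCM of 2-vinylaryl allyl and 1,1-dimethylallyl ethers to 2H-chromenes. The one ring closed is the six-membered 2H-pyran (O-4', C2'', C3'', C4'', C5', C4'), closed at its endocyclic double bond by joining the two internal alkene carbons, and the gem-dimethyl effect and the ortho placement of both arms help the closure. No stereocentre is made, and C3 is remote and untouched. The step needs chemoselectivity among three alkenes: the trisubstituted prenyl alkene takes up ruthenium far more slowly than the styrene, it is meta to the vinyl group and cannot cyclise with it, and its only conceivable closure, with the tert-allyl arm, would be a slower seven-membered oxepine formation. Dilution, removal of ethylene and benzoquinone hold back dimerisation, ethenolysis of the prenyl group and hydride-induced alkene migration, and a [3,3] shift of the ether has no productive outlet because C3', C5' and C1' are all fully substituted.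

**Step 20**
Reactants: 27 bis-TBS ether of the (3R) target
Product: 28 target, (3R)-7,2'-dihydroxy-3'-prenyl-2'',2''-dimethylpyrano[4',5'] isoflavan (CNP0331403.1)
Conditions: TBAF (2.4 equiv), AcOH (2.4 equiv), THF, 0 °C
Reagents that add atoms: none
Why: Fluoride desilylation of both aryl silyl ethers under buffered, non-acidic conditions leaves the chromene and the ortho-prenylphenol uncyclised and does not touch C3.

**Compound list**
1 | 5-bromo-2,4-dihydroxybenzaldehyde | O=Cc1cc(Br)c(O)cc1O | starting material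
2 | prenyl bromide | CC(C)=CCBr | starting material
3 | 5-bromo-2,4-dihydroxy-3-prenylbenzaldehyde | O=Cc1cc(Br)c(O)c(CC=C(C)C)c1O | intermediate
4 | 4-(allyloxy)-5-bromo-2-hydroxy-3-prenylbenzaldehyde | O=Cc1cc(Br)c(OCC=C)c(CC=C(C)C)c1O | intermediate
5 | 4-(allyloxy)-5-bromo-2-(TBSO)-3-prenylbenzaldehyde | O=Cc1cc(Br)c(OCC=C)c(CC=C(C)C)c1O[Si](C)(C)C(C)(C)C | intermediate
6 | 4-(allyloxy)-5-bromo-1-(2-methoxyvinyl)-2-(TBSO)-3-prenylbenzene (E/Z mixture) | COC=Cc1cc(Br)c(OCC=C)c(CC=C(C)C)c1O[Si](C)(C)C(C)(C)C | intermediate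
7 | [4-(allyloxy)-5-bromo-2-(TBSO)-3-prenylphenyl]acetaldehyde | O=CCc1cc(Br)c(OCC=C)c(CC=C(C)C)c1O[Si](C)(C)C(C)(C)C | intermediate
8 | [4-(allyloxy)-5-bromo-2-(TBSO)-3-prenylphenyl]acetic acid | OC(=O)Cc1cc(Br)c(OCC=C)c(CC=C(C)C)c1O[Si](C)(C)C(C)(C)C | intermediate
9 | (R)-4-benzyloxazolidin-2-one | O=C1N[C@H](Cc2ccccc2)CO1 | starting material
10 | pivaloyl mixed anhydride of 8 (not isolated) | CC(C)(C)C(=O)OC(=O)Cc1cc(Br)c(OCC=C)c(CC=C(C)C)c1O[Si](C)(C)C(C)(C)C | intermediate
11 | (R)-4-benzyl-3-{[4-(allyloxy)-5-bromo-2-(TBSO)-3-prenylphenyl]acetyl}oxazolidin-2-one | O=C(Cc1cc(Br)c(OCC=C)c(CC=C(C)C)c1O[Si](C)(C)C(C)(C)C)N1[C@H](Cc2ccccc2)COC1=O | intermediate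
12 | 2,4-dihydroxybenzaldehyde | O=Cc1ccc(O)cc1O | starting material
13 | 4-(TBSO)-2-hydroxybenzaldehyde | O=Cc1ccc(O[Si](C)(C)C(C)(C)C)cc1O | intermediate
14 | 2-(allyloxy)-4-(TBSO)benzaldehyde | O=Cc1ccc(O[Si](C)(C)C(C)(C)C)cc1OCC=C | intermediate
15 | [2-(allyloxy)-4-(TBSO)phenyl]methanol | OCc1ccc(O[Si](C)(C)C(C)(C)C)cc1OCC=C | intermediate
16 | 2-(allyloxy)-4-(TBSO)benzyl bromide | BrCc1ccc(O[Si](C)(C)C(C)(C)C)cc1OCC=C | intermediate
17 | sodium Z-enolate of 11 (not isolated) | [Na+].[O-]/C(=C\c1cc(Br)c(OCC=C)c(CC=C(C)C)c1O[Si](C)(C)C(C)(C)C)N1[C@H](Cc2ccccc2)COC1=O | intermediate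
18 | (R)-4-benzyl-3-{(2R)-3-[2-(allyloxy)-4-(TBSO)phenyl]-2-[4-(allyloxy)-5-bromo-2-(TBSO)-3-prenylphenyl]propanoyl}oxazolidin-2-one | O=C([C@H](Cc1ccc(O[Si](C)(C)C(C)(C)C)cc1OCC=C)c1cc(Br)c(OCC=C)c(CC=C(C)C)c1O[Si](C)(C)C(C)(C)C)N1[C@H](Cc2ccccc2)COC1=O | intermediate
19 | (2R)-3-[2-(allyloxy)-4-(TBSO)phenyl]-2-[4-(allyloxy)-5-bromo-2-(TBSO)-3-prenylphenyl]propan-1-ol | OC[C@H](Cc1ccc(O[Si](C)(C)C(C)(C)C)cc1OCC=C)c1cc(Br)c(OCC=C)c(CC=C(C)C)c1O[Si](C)(C)C(C)(C)C | intermediate
20 | (2R)-2-[5-bromo-4-hydroxy-2-(TBSO)-3-prenylphenyl]-3-[2-hydroxy-4-(TBSO)phenyl]propan-1-ol | OC[C@H](Cc1ccc(O[Si](C)(C)C(C)(C)C)cc1O)c1cc(Br)c(O)c(CC=C(C)C)c1O[Si](C)(C)C(C)(C)C | intermediate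
21 | (3R)-5'-bromo-4'-hydroxy-3'-prenyl-7,2'-bis(TBSO)isoflavan | CC(C)=CCc1c(O)c(Br)cc([C@@H]2COc3cc(O[Si](C)(C)C(C)(C)C)ccc3C2)c1O[Si](C)(C)C(C)(C)C | intermediate
22 | (3R)-4'-hydroxy-3'-prenyl-5'-vinyl-7,2'-bis(TBSO)isoflavan | C=Cc1cc([C@@H]2COc3cc(O[Si](C)(C)C(C)(C)C)ccc3C2)c(O[Si](C)(C)C(C)(C)C)c(CC=C(C)C)c1O | intermediate
23 | 2-methylbut-3-en-2-ol | CC(C)(O)C=C | starting material
24 | lithium 2-methylbut-3-en-2-olate (not isolated) | [Li+].CC(C)([O-])C=C | intermediate
25 | tert-butyl 2-methylbut-3-en-2-yl carbonate | CC(C)(C)OC(=O)OC(C)(C)C=C | intermediate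
26 | (3R)-4'-(2-methylbut-3-en-2-yloxy)-3'-prenyl-5'-vinyl-7,2'-bis(TBSO)isoflavan (RCM precursor) | C=CC(C)(C)Oc1c(C=C)cc([C@@H]2COc3cc(O[Si](C)(C)C(C)(C)C)ccc3C2)c(O[Si](C)(C)C(C)(C)C)c1CC=C(C)C | intermediate
27 | bis-TBS ether of the (3R) target (RCM product) | CC(C)=CCc1c(O[Si](C)(C)C(C)(C)C)c([C@@H]2COc3cc(O[Si](C)(C)C(C)(C)C)ccc3C2)cc2c1OC(C)(C)C=C2 | intermediate
28 | CNP0331403.1, (3R)-configured | CC(C)=CCc1c(O)c([C@@H]2COc3cc(O)ccc3C2)cc2c1OC(C)(C)C=C2 | target

**Step count**
Total steps: 20.
Longest linear sequence: 15 (steps 1–7, 12–16, 18–20).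

**Steps most likely to fail**

1. **Step 19 (key step).** The alkene next to the quaternary carbon may engage too slowly. The catalyst may rest as a chelated 2-alkoxybenzylidene. Styrene dimerisation and attack of Ru=CH2 on the prenyl group (loss of isobutene) may then overtake ring closure.
   Fallback: this sets out from 21. A Heck reaction with 23 (Pd(OAc)2, P(o-tol)3, Et3N, MeCN, 80 °C) should give (3R)-4'-hydroxy-5'-[(E)-3-hydroxy-3-methylbut-1-en-1-yl]-3'-prenyl-7,2'-bis(TBSO)isoflavan F1. Warming with PPTS in toluene should ionise the tertiary allylic alcohol to the ortho-quinone methide, which closes by oxa-6π electrocyclisation. The route is rejoined at 27.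

2. **Step 18.** The doubly ortho-substituted phenoxide may attack the primary terminus of the π-allyl complex, or palladium may re-ionise the product. Either process drifts to the linear O-prenyl ether.
   Fallback: this sets out from 22. Copper-catalysed propargylation with 3-chloro-3-methylbut-1-yne (CuCl2 cat., DBU, dry MeCN, 0 °C) should give (3R)-4'-(2-methylbut-3-yn-2-yloxy)-3'-prenyl-5'-vinyl-7,2'-bis(TBSO)isoflavan F2. Lindlar semihydrogenation (H2, Pd/CaCO3–Pb, quinoline, EtOAc) should reduce only the alkyne. The route is rejoined at 26.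

3. **Step 1.** O-alkylation and double alkylation may outrun C3-alkylation of the deactivated bromophenolate.
   Fallback: this sets out from 1.
   - The 4-OH is etherified with 3-chloro-3-methylbut-1-yne (K2CO3, KI, acetone, reflux) to 5-bromo-2-hydroxy-4-[(2-methylbut-3-yn-2-yl)oxy]benzaldehyde F3.
   - Lindlar semihydrogenation gives 5-bromo-2-hydroxy-4-[(2-methylbut-3-en-2-yl)oxy]benzaldehyde F4.
   - Heating in N,N-diethylaniline (about 120 °C) should trigger the aromatic Claisen rearrangement. With C5 blocked by bromine, it can rearomatise only at C3, and allyl inversion delivers the normal prenyl group. The route is rejoined at 3.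

**Further compounds**
F1 | step 19 | (3R)-4'-hydroxy-5'-[(E)-3-hydroxy-3-methylbut-1-en-1-yl]-3'-prenyl-7,2'-bis(TBSO)isoflavan | CC(C)(O)/C=C/c1cc([C@@H]2COc3cc(O[Si](C)(C)C(C)(C)C)ccc3C2)c(O[Si](C)(C)C(C)(C)C)c(CC=C(C)C)c1O
F2 | step 18 | (3R)-4'-(2-methylbut-3-yn-2-yloxy)-3'-prenyl-5'-vinyl-7,2'-bis(TBSO)isoflavan | C#CC(C)(C)Oc1c(C=C)cc([C@@H]2COc3cc(O[Si](C)(C)C(C)(C)C)ccc3C2)c(O[Si](C)(C)C(C)(C)C)c1CC=C(C)C
F3 | step 1 | 5-bromo-2-hydroxy-4-[(2-methylbut-3-yn-2-yl)oxy]benzaldehyde | O=Cc1cc(Br)c(OC(C)(C)C#C)cc1O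
F4 | step 1 | 5-bromo-2-hydroxy-4-[(2-methylbut-3-en-2-yl)oxy]benzaldehyde | O=Cc1cc(Br)c(OC(C)(C)C=C)cc1O
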